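## The problem

The target is a propan-1-one with all three carbons fully substituted. C1 is the ketone carbon bonded to ring A (2-hydroxy-4-methoxyphenyl). C2 carries the chromone through C3' (ring D is its benzo ring, with the 7-hydroxyl), and C3 carries rings B and C, two identical 4-hydroxyphenyl groups. Because rings B and C are the same, C3 is not stereogenic and C2 (R) is the only stereocenter; no second center can relay or correct it, so its configuration must come from a chiral reagent or catalyst. The C2–H bond is α to the C1 aryl ketone and allylic to the C2'=C3' bond of the pyranone, so once both neighbours are in place the center can racemize by enolization under base, acid or heat. The pyranone ring is opened by hydroxide, alkoxides and amines and is attacked at C2' and C4' by aryllithium and Grignard reagents, which excludes the obvious polar ways of attaching ring A late. Four phenols must be freed at the end beside a methyl ether that stays, under conditions that are neither acidic nor basic. The enabling feature is that C2 has, apart from hydrogen and C3, two one-carbon neighbours, C1 and C3', and both can be written at the hydroxymethyl level. The resulting 2-(diarylmethyl)propane-1,3-diol holds C1, C2, C3', C3 and rings B and C, is prochiral at C2 and has no acidic C2–H, so telling its two enantiotopic arms apart fixes C2 where it cannot epimerize.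

## Retrosynthesis

**29 back to 28.** Only the four O–benzyl bonds are cut; the skeleton is untouched. Benzyl is preferred over silyl ethers (fluoride is basic enough to enolize C2), acetals (acid) and methyl ethers (their cleavage would also take the ring A methoxy group), because hydrogenolysis runs at neutral pH. The forward step must spare the C2'=C3' bond and the C1 ketone.

**28 back to 23 and 27.** The C1–ring A bond is cut. The neighbouring cut, C1–C2, would build C2 through an enolate and give up stereocontrol, and addition of an aryl-metal to a C1 aldehyde or amide would also strike the chromone. Acyl cross-coupling of thioester 23 with boronic acid 27 needs neither base nor a hard nucleophile. The forward reaction must couple a hindered, α-branched thioester without epimerization or decarbonylation.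

**23 back to 20.** No skeletal bond is cut: C1 is taken down from the thioester through acid 22 and the transient aldehyde 21 to the primary alcohol 20. This keeps C2 without a carbonyl neighbour for as long as possible. The forward oxidation must pass the enolizable aldehyde quickly.

**20 back to 17.** The O1'–C2' and C2'–C3' bonds of the pyranone are cut and C2' is removed as a one-carbon electrophile. Joining a ready-made 3-halochromone to C2 would instead need a secondary alkyl-metal at the stereocenter, which would not hold its configuration. Ketone 17 is open-chain, and C2 is β to its carbonyl and so not enolizable. The forward step runs through enaminone 18 and silyl ether 19 and can use acid, which also unmasks the C1 arm.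

**17 back to 11 and 14.** The C3'–C4' bond is cut: phenol 17 comes from its acetate 16, and 16 from alkylzinc iodide 15 (made from iodide 11) and acid chloride 14. The opposite polarity, an aldehyde on the C3' arm and an aryl-metal, would put a carbonyl next to C2 with a β-oxygen leaving group. In 15 zinc sits on CH2 and the nearest oxygen is on the γ-carbon, so neither elimination nor loss of configuration is open. Chloride 14 comes from acid 12 through acetate 13; the acetate tolerates acid chloride formation and leaves under conditions that spare silyl and benzyl ethers.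

**11 back to 8.** Functional group changes only: iodide 11 from alcohol 10, 10 from silyl ether acetate 9, and 9 from monoacetate 8. The sequence puts silyl on the future C1 arm and iodide on the future C3' arm, and so decides that 8 with S configuration leads to 29 with R configuration.

**8 back to 6 and 7 (key step).** Only an O–acetyl bond is cut, but precursor 6 is achiral. The whole stereochemical problem becomes a choice between two enantiotopic CH2OH groups. Unlike cuts that create C2 by C–C bond formation next to a carbonyl, this one sets the center where it is configurationally inert. The forward reaction must acetylate one arm only, and always the same one.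

**6 back to 1, 2 and 4.** Diol 6 comes from malonate 5 by reduction. In 5 the C3–aryl bond is cut to arylidene malonate 3 and Grignard reagent 4, and the C2=C3 bond of 3 leads to aldehyde 1 and diethyl malonate 2. Acid-catalysed alkylation of malonate with a diarylmethanol was the neighbouring option; conjugate addition is preferred because malonate is a weak nucleophile towards benzhydryl cations, which tend to end as the symmetrical ether.

**27 back to 24.** The C–B bond is cut to bromide 25 (through aryllithium 26), and the O–benzyl bond of 25 to bromophenol 24. The bromine fixes boron ortho to the benzyloxy group and para to methoxy, a position that directed lithiation of the ether would not select.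

## Roads not taken

**Alternative 1:** The cut removes both C3–aryl bonds at once and leads back to a methyl group. The α-methyl quinolin-8-yl amide A1 would be arylated twice at CH3 by aryl iodide A2 under a divalent palladium carboxylate and a silver carboxylate, through a five-membered palladacycle held by the bidentate amide, to give the β,β-diaryl amide A3.
- Merits: it uses the identity of rings B and C better than any other plan, forms two skeletal bonds in one operation with the chromone already present, and never has to tell two arms apart.
- Weak points: C2 must already be set in A1 by a separate asymmetric step. It then sits α to an amide and allylic to the pyranone through a hot, carboxylate-buffered reaction. The second arylation must occur at a benzylic methylene beside a crowded C2. C2'–H of the chromone is itself a site of palladium-mediated arylation. The directing amide must finally be turned into the ring A ketone, which needs forcing hydrolysis or activation at the center that racemizes most easily.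
- Comparison: in bond economy this road is better than the chosen one. The chosen plan sets against it that the source of chirality lies inside the plan, that C2 has no carbonyl neighbour until step 13, and that C1 is introduced as a thioester made for coupling, not as an amide that has to be broken.

**Alternative 2:** The cut is the C3'–C4' bond, with C2 created by protonation. In aldehyde A4 the ring D aldehyde is tied through its ortho oxygen to a trisubstituted enone bearing ring A and the diarylmethyl group. It would undergo an intramolecular Stetter reaction under a chiral triazolium-derived carbene: the Breslow intermediate adds to C3', the enolate is protonated at C2, and chroman-4-one A5 results.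
- Merits: a catalytic enantioselective C–C bond formation closes the pyranone ring and sets C2 in one step on a fully assembled skeleton, with clearly fewer steps.
- Weak points: the acceptor is α-branched with a diarylmethyl group, a class on which Stetter reactions are slow. C2 is set by diastereoselective protonation relative to the new C3' center and is born α to the C1 ketone in a basic medium that can undo it. The chromanone must then be dehydrogenated across C2'–C3' while C2–H is left alone, although loss of hydrogen from C3' and C2 would give a fully conjugated ene-dione and erase the stereocenter.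
- Comparison: this road is shorter and makes the center more elegantly. The chosen plan offers in return a chromone formed directly at the right oxidation level and a stereocenter never generated by protonation nor exposed to an oxidant beside a ketone.

**Alternative 3:** The cut is the C3–ring B bond, made inside a flavanone. Boronic acid A7 would add to C2 of the 7-methoxychromone half of bichromone A6 under a rhodium chiral-diene catalyst with a phosphate base, the other half being switched off as its phenoxide. Protonation would give the trans-2,3-disubstituted chroman-4-one A8, in which the ring A oxygen is still bonded to C3.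
- Merits: rhodium-catalysed asymmetric arylation of chromones is established, the ring A phenol needs no protecting group, the trans relationship lets the C3 center dictate C2 thermodynamically, and the sequence is the shortest on paper.
- Weak points: the reacting chromone carries a 3-substituent, which slows conjugate addition strongly, and site selection between the halves rests on one ionized phenol. The C3–O bond must later be exchanged for ring C by ionization at C3 or by ring opening to a chalcone. After that C3 is no longer stereogenic and C2 must hold its configuration alone, next to a cation or after passing through an sp2 carbon.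
- Comparison: this road is better in step count and protecting-group economy. The chosen plan sets against it a stereocenter that is installed directly and never depends on a second, temporary one.

Key step: step 4

Assumption: Candida antarctica lipase B is taken to acetylate the pro-S hydroxymethyl group of 6, so that 8 has the S configuration; the sense has to be confirmed on the first run, and the fallback for step 4 lets either sense be chosen.

## Route

Step 1
Reactants: 1 4-(benzyloxy)benzaldehyde; 2 diethyl malonate
Product: 3 diethyl 2-[4-(benzyloxy)benzylidene]malonate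
Conditions: piperidine (cat.), AcOH (cat.), toluene, reflux, Dean–Stark
Reagents that add atoms: none
Why: Knoevenagel condensation; the amine/acid pair activates the aldehyde as its iminium ion and azeotropic removal of water drives the electron-rich aldehyde to the arylidene malonate.

Step 2
Reactants: 3 diethyl 2-[4-(benzyloxy)benzylidene]malonate; 4 [4-(benzyloxy)phenyl]magnesium bromide
Product: 5 diethyl 2-{bis[4-(benzyloxy)phenyl]methyl}malonate
Conditions: CuI (10 mol %), THF, −20 °C to rt; then 1 M HCl
Reagents that add atoms: none
Why: Copper-catalysed conjugate addition of an aryl Grignard reagent to an arylidene malonate, a doubly activated acceptor that resists 1,2-addition; both aryl groups are identical, so C3 is not a stereocenter.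

Step 3
Reactants: 5 diethyl 2-{bis[4-(benzyloxy)phenyl]methyl}malonate
Product: 6 2-{bis[4-(benzyloxy)phenyl]methyl}propane-1,3-diol
Conditions: LiAlH4, THF, 0 °C to reflux; then H2O, aq. NaOH
Reagents that add atoms: none
Why: Hydride reduction of both esters to primary alcohols; benzyl aryl ethers are inert, and excess hydride at reflux is used because part of the malonate is held back as its enolate.

Step 4
Reactants: 6 2-{bis[4-(benzyloxy)phenyl]methyl}propane-1,3-diol; 7 vinyl acetate
Product: 8 (S)-3-hydroxy-2-{bis[4-(benzyloxy)phenyl]methyl}propyl acetate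
Conditions: Novozym 435 (immobilized Candida antarctica lipase B), 7 (5 equiv), MTBE–THF, 30 °C, stopped when 6 is consumed
Reagents that add atoms: none
Why: Lipase-catalysed irreversible transesterification: the active-site serine is acetylated by vinyl acetate, vinyl alcohol leaves as acetaldehyde, and one hydroxymethyl arm of 6 attacks the acetyl enzyme through a tetrahedral intermediate held in the oxyanion hole. The closest known reaction type is the lipase-catalysed monoacetylation of prochiral 2-substituted propane-1,3-diols with vinyl acetate. No skeletal bond forms and no ring closes. The new stereocenter C2 is controlled by the enzyme alone: the bulky diarylmethyl group should fit the chiral active site in a single productive orientation, which presents only one of the two enantiotopic CH2OH groups to the acetyl serine. The step needs enantiotopic-group selectivity and a stop at the monoacetate; the substrate helps through the large size difference between the diarylmethyl group and hydrogen at C2 and through two unhindered primary hydroxyls. Monoacetate of the wrong hand still carries the arm the enzyme prefers, so it should be drained fastest into the achiral diacetate, and the enantiomeric purity of 8 should rise with slight over-conversion. C2 has no carbonyl neighbour here and cannot epimerize; only acetyl migration between the arms could erode it, so 8 is silylated without storage.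

Step 5
Reactants: 8 (S)-3-hydroxy-2-{bis[4-(benzyloxy)phenyl]methyl}propyl acetate
Product: 9 (R)-3-[(tert-butyldimethylsilyl)oxy]-2-{bis[4-(benzyloxy)phenyl]methyl}propyl acetate
Conditions: TBSCl, imidazole, DMF, 0 °C to rt
Reagents that add atoms: tert-butyldimethylsilyl chloride, CC(C)(C)[Si](C)(C)Cl
Why: Imidazole-promoted silylation of a primary alcohol; the base is too weak to move the acetate, and the silyl ether marks the arm that becomes C1 (the descriptor changes by priority only).

Step 6
Reactants: 9 (R)-3-[(tert-butyldimethylsilyl)oxy]-2-{bis[4-(benzyloxy)phenyl]methyl}propyl acetate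
Product: 10 (R)-3-[(tert-butyldimethylsilyl)oxy]-2-{bis[4-(benzyloxy)phenyl]methyl}propan-1-ol
Conditions: K2CO3 (0.2 equiv), MeOH, 0 °C
Reagents that add atoms: none
Why: Base-catalysed methanolysis of the acetate; at 0 °C with catalytic carbonate the primary TBS ether should neither cleave nor migrate to the other arm, which would racemize C2.

Step 7
Reactants: 10 (R)-3-[(tert-butyldimethylsilyl)oxy]-2-{bis[4-(benzyloxy)phenyl]methyl}propan-1-ol
Product: 11 (S)-tert-butyl(3-iodo-2-{bis[4-(benzyloxy)phenyl]methyl}propoxy)dimethylsilane
Conditions: I2, PPh3, imidazole, CH2Cl2, 0 °C to rt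
Reagents that add atoms: iodine, II
Why: Appel-type iodination through the alkoxyphosphonium salt and SN2 displacement by iodide at CH2; C2 is not involved and the silyl ether is stable.

Step 8
Reactants: 12 4-(benzyloxy)-2-hydroxybenzoic acid
Product: 13 2-(acetyloxy)-4-(benzyloxy)benzoic acid
Conditions: Ac2O, pyridine, 0 °C to rt; then aq. HCl
Reagents that add atoms: acetic anhydride, CC(=O)OC(C)=O
Why: O-Acetylation of a salicylic acid phenol (any mixed anhydride is hydrolysed on work-up); the acetate masks the phenol through acid chloride formation and the zinc coupling.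

Step 9
Reactants: 13 2-(acetyloxy)-4-(benzyloxy)benzoic acid
Product: 14 2-(acetyloxy)-4-(benzyloxy)benzoyl chloride
Conditions: (COCl)2, DMF (cat.), CH2Cl2, 0 °C to rt; used crude
Reagents that add atoms: oxalyl chloride, O=C(Cl)C(=O)Cl
Why: Acid chloride formation through the catalytic chloroiminium species; aryl acetate and benzyl ether are unaffected, as in the known O-acetylsalicyloyl chloride.

Step 10
Reactants: 11 (S)-tert-butyl(3-iodo-2-{bis[4-(benzyloxy)phenyl]methyl}propoxy)dimethylsilane; 14 2-(acetyloxy)-4-(benzyloxy)benzoyl chloride
Product: 16 5-(benzyloxy)-2-[(S)-4,4-bis[4-(benzyloxy)phenyl]-3-{[(tert-butyldimethylsilyl)oxy]methyl}butanoyl]phenyl acetate, via alkylzinc iodide 15 (not isolated)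
Conditions: Zn dust (activated with BrCH2CH2Br and TMSCl), LiCl, THF, 40 °C; then 14, Pd(PPh3)4 (5 mol %), THF, 0 °C to rt
Reagents that add atoms: zinc, [Zn] (held only in intermediate 15)
Why: Zinc insertion into the primary C–I bond followed by Negishi acylation (oxidative addition of the aroyl chloride to zerovalent palladium, transmetalation, reductive elimination). Zinc sits on CH2 with the nearest oxygen on the γ-carbon, so neither β-elimination nor loss of configuration at C2 is possible, and alkylzinc halides leave the aryl acetate and the new ketone alone.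

Step 11
Reactants: 16 5-(benzyloxy)-2-[(S)-4,4-bis[4-(benzyloxy)phenyl]-3-{[(tert-butyldimethylsilyl)oxy]methyl}butanoyl]phenyl acetate
Product: 17 (S)-1-[4-(benzyloxy)-2-hydroxyphenyl]-4,4-bis[4-(benzyloxy)phenyl]-3-{[(tert-butyldimethylsilyl)oxy]methyl}butan-1-one
Conditions: K2CO3 (0.2 equiv), MeOH–THF, 0 °C
Reagents that add atoms: none
Why: Methanolysis of a phenyl acetate, far faster than any reaction at the alkyl silyl ether; it frees the ortho phenol needed for ring closure, and C2 is β to the ketone and not enolizable.

Step 12
Reactants: 17 (S)-1-[4-(benzyloxy)-2-hydroxyphenyl]-4,4-bis[4-(benzyloxy)phenyl]-3-{[(tert-butyldimethylsilyl)oxy]methyl}butan-1-one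
Product: 20 (R)-7-(benzyloxy)-3-{1,1-bis[4-(benzyloxy)phenyl]-3-hydroxypropan-2-yl}-4H-chromen-4-one, via enaminone 18 (not isolated), via silyl ether chromone 19 (not isolated)
Conditions: DMF-DMA, toluene, 100 °C; concentrate; then 2 M aq. HCl, THF, rt
Reagents that add atoms: N,N-dimethylformamide dimethyl acetal, COC(OC)N(C)C
Why: Enaminone route to 3-substituted chromones: the formamide acetal condenses at the α-methylene of the o-hydroxyaryl ketone, acid triggers 6-endo oxa-Michael addition of the phenol and loss of dimethylamine, and the same aqueous acid hydrolyses the primary TBS ether. C2 is never α to a carbonyl in this step.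

Step 13
Reactants: 20 (R)-7-(benzyloxy)-3-{1,1-bis[4-(benzyloxy)phenyl]-3-hydroxypropan-2-yl}-4H-chromen-4-one
Product: 22 (R)-2-[7-(benzyloxy)-4-oxo-4H-chromen-3-yl]-3,3-bis[4-(benzyloxy)phenyl]propanoic acid, via aldehyde 21 (not isolated)
Conditions: TEMPO (20 mol %), PhI(OAc)2 (2.2 equiv), MeCN–H2O, rt
Reagents that add atoms: water, O
Why: Oxoammonium-mediated oxidation of the primary alcohol to the aldehyde, hydration and second oxidation to the acid; the medium is weakly acidic with no base and no hypochlorite, so the enolizable aldehyde should be consumed as it forms and the electron-rich rings are not halogenated.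

Step 14
Reactants: 22 (R)-2-[7-(benzyloxy)-4-oxo-4H-chromen-3-yl]-3,3-bis[4-(benzyloxy)phenyl]propanoic acid
Product: 23 S-phenyl (R)-2-[7-(benzyloxy)-4-oxo-4H-chromen-3-yl]-3,3-bis[4-(benzyloxy)phenyl]propanethioate
Conditions: PhSSPh, PBu3, CH2Cl2, 0 °C to rt
Reagents that add atoms: diphenyl disulfide, c1ccc(SSc2ccccc2)cc1
Why: Mukaiyama-type redox condensation: phosphine and disulfide give a thiophosphonium thiolate, the acid is activated as its acyloxyphosphonium ion and acylates benzenethiolate. No amine base or acylpyridinium is present, which avoids ketene formation and racemization at C2.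

Step 15
Reactants: 24 2-bromo-5-methoxyphenol
Product: 25 2-(benzyloxy)-1-bromo-4-methoxybenzene
Conditions: BnBr, K2CO3, DMF, rt
Reagents that add atoms: benzyl bromide, BrCc1ccccc1
Why: Williamson benzylation of the phenol.

Step 16
Reactants: 25 2-(benzyloxy)-1-bromo-4-methoxybenzene
Product: 27 [2-(benzyloxy)-4-methoxyphenyl]boronic acid, via aryllithium 26 (not isolated)
Conditions: n-BuLi, THF, −78 °C; B(OiPr)3, −78 °C to rt; then 1 M HCl
Reagents that add atoms: triisopropyl borate, CC(C)OB(OC(C)C)OC(C)C; water, O
Why: Bromine–lithium exchange, borylation and hydrolysis; at −78 °C the aryllithium should be trapped before it can deprotonate its own benzylic CH2.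

Step 17
Reactants: 23 S-phenyl (R)-2-[7-(benzyloxy)-4-oxo-4H-chromen-3-yl]-3,3-bis[4-(benzyloxy)phenyl]propanethioate; 27 [2-(benzyloxy)-4-methoxyphenyl]boronic acid
Product: 28 (R)-7-(benzyloxy)-3-{1-[2-(benzyloxy)-4-methoxyphenyl]-3,3-bis[4-(benzyloxy)phenyl]-1-oxopropan-2-yl}-4H-chromen-4-one
Conditions: Pd2(dba)3 (2.5 mol %), P(2-furyl)3 (10 mol %), CuTC [Cu(O2C-2-C4H3S), monovalent copper] (1.5 equiv), THF, rt to 45 °C
Reagents that add atoms: none
Why: Liebeskind–Srogl acyl cross-coupling: zerovalent palladium inserts into the C(O)–S bond, the copper carboxylate binds the thiolate and activates the boronic acid for base-free transmetalation, and reductive elimination gives the ketone. No base and no hard carbon nucleophile are present, so the chromone is left alone and the α-stereocenter should be retained, as in couplings of α-amino thioesters.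

Step 18
Reactants: 28 (R)-7-(benzyloxy)-3-{1-[2-(benzyloxy)-4-methoxyphenyl]-3,3-bis[4-(benzyloxy)phenyl]-1-oxopropan-2-yl}-4H-chromen-4-one
Product: 29 (R)-7-hydroxy-3-[1-(2-hydroxy-4-methoxyphenyl)-3,3-bis(4-hydroxyphenyl)-1-oxopropan-2-yl]-4H-chromen-4-one
Conditions: H2 (1 atm), Pd/C (10 wt %), EtOAc–EtOH, rt, stopped after uptake of four equivalents
Reagents that add atoms: none
Why: Hydrogenolysis of four aryl benzyl ethers at neutral pH, which should be faster than reduction of the 3-substituted chromone double bond or the aryl ketone; the methyl ether is inert and C2 is not exposed to acid or base.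

## Compound list

1 | 4-(benzyloxy)benzaldehyde | O=Cc1ccc(OCc2ccccc2)cc1 | starting material
2 | diethyl malonate | CCOC(=O)CC(=O)OCC | starting material
3 | diethyl 2-[4-(benzyloxy)benzylidene]malonate | CCOC(=O)C(=Cc1ccc(OCc2ccccc2)cc1)C(=O)OCC | intermediate
4 | [4-(benzyloxy)phenyl]magnesium bromide (THF solution) | Br[Mg]c1ccc(OCc2ccccc2)cc1 | starting material
5 | diethyl 2-{bis[4-(benzyloxy)phenyl]methyl}malonate | CCOC(=O)C(C(=O)OCC)C(c1ccc(OCc2ccccc2)cc1)c1ccc(OCc2ccccc2)cc1 | intermediate
6 | 2-{bis[4-(benzyloxy)phenyl]methyl}propane-1,3-diol | OCC(CO)C(c1ccc(OCc2ccccc2)cc1)c1ccc(OCc2ccccc2)cc1 | intermediate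
7 | vinyl acetate | C=COC(C)=O | starting material
8 | (S)-3-hydroxy-2-{bis[4-(benzyloxy)phenyl]methyl}propyl acetate | OC[C@@H](COC(C)=O)C(c1ccc(OCc2ccccc2)cc1)c1ccc(OCc2ccccc2)cc1 | intermediate
9 | (R)-3-[(tert-butyldimethylsilyl)oxy]-2-{bis[4-(benzyloxy)phenyl]methyl}propyl acetate | CC(C)(C)[Si](C)(C)OC[C@@H](COC(C)=O)C(c1ccc(OCc2ccccc2)cc1)c1ccc(OCc2ccccc2)cc1 | intermediate
10 | (R)-3-[(tert-butyldimethylsilyl)oxy]-2-{bis[4-(benzyloxy)phenyl]methyl}propan-1-ol | CC(C)(C)[Si](C)(C)OC[C@@H](CO)C(c1ccc(OCc2ccccc2)cc1)c1ccc(OCc2ccccc2)cc1 | intermediate
11 | (S)-tert-butyl(3-iodo-2-{bis[4-(benzyloxy)phenyl]methyl}propoxy)dimethylsilane | CC(C)(C)[Si](C)(C)OC[C@@H](CI)C(c1ccc(OCc2ccccc2)cc1)c1ccc(OCc2ccccc2)cc1 | intermediate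
12 | 4-(benzyloxy)-2-hydroxybenzoic acid | OC(=O)c1ccc(OCc2ccccc2)cc1O | starting material
13 | 2-(acetyloxy)-4-(benzyloxy)benzoic acid | CC(=O)Oc1cc(OCc2ccccc2)ccc1C(=O)O | intermediate
14 | 2-(acetyloxy)-4-(benzyloxy)benzoyl chloride | CC(=O)Oc1cc(OCc2ccccc2)ccc1C(Cl)=O | intermediate
15 | {(S)-3-[(tert-butyldimethylsilyl)oxy]-2-{bis[4-(benzyloxy)phenyl]methyl}propyl}zinc iodide (not isolated) | CC(C)(C)[Si](C)(C)OC[C@@H](C[Zn]I)C(c1ccc(OCc2ccccc2)cc1)c1ccc(OCc2ccccc2)cc1 | intermediate
16 | 5-(benzyloxy)-2-[(S)-4,4-bis[4-(benzyloxy)phenyl]-3-{[(tert-butyldimethylsilyl)oxy]methyl}butanoyl]phenyl acetate | CC(C)(C)[Si](C)(C)OC[C@@H](CC(=O)c1ccc(OCc2ccccc2)cc1OC(C)=O)C(c1ccc(OCc2ccccc2)cc1)c1ccc(OCc2ccccc2)cc1 | intermediate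
17 | (S)-1-[4-(benzyloxy)-2-hydroxyphenyl]-4,4-bis[4-(benzyloxy)phenyl]-3-{[(tert-butyldimethylsilyl)oxy]methyl}butan-1-one | CC(C)(C)[Si](C)(C)OC[C@@H](CC(=O)c1ccc(OCc2ccccc2)cc1O)C(c1ccc(OCc2ccccc2)cc1)c1ccc(OCc2ccccc2)cc1 | intermediate
18 | (R)-1-[4-(benzyloxy)-2-hydroxyphenyl]-4,4-bis[4-(benzyloxy)phenyl]-3-{[(tert-butyldimethylsilyl)oxy]methyl}-2-[(dimethylamino)methylidene]butan-1-one (alkene geometry not assigned; not isolated) | CC(C)(C)[Si](C)(C)OC[C@@H](C(=CN(C)C)C(=O)c1ccc(OCc2ccccc2)cc1O)C(c1ccc(OCc2ccccc2)cc1)c1ccc(OCc2ccccc2)cc1 | intermediate
19 | (R)-7-(benzyloxy)-3-{1,1-bis[4-(benzyloxy)phenyl]-3-[(tert-butyldimethylsilyl)oxy]propan-2-yl}-4H-chromen-4-one (not isolated) | CC(C)(C)[Si](C)(C)OC[C@@H](c1coc2cc(OCc3ccccc3)ccc2c1=O)C(c1ccc(OCc2ccccc2)cc1)c1ccc(OCc2ccccc2)cc1 | intermediate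
20 | (R)-7-(benzyloxy)-3-{1,1-bis[4-(benzyloxy)phenyl]-3-hydroxypropan-2-yl}-4H-chromen-4-one | OC[C@@H](c1coc2cc(OCc3ccccc3)ccc2c1=O)C(c1ccc(OCc2ccccc2)cc1)c1ccc(OCc2ccccc2)cc1 | intermediate
21 | (R)-2-[7-(benzyloxy)-4-oxo-4H-chromen-3-yl]-3,3-bis[4-(benzyloxy)phenyl]propanal (not isolated) | O=C[C@@H](c1coc2cc(OCc3ccccc3)ccc2c1=O)C(c1ccc(OCc2ccccc2)cc1)c1ccc(OCc2ccccc2)cc1 | intermediate
22 | (R)-2-[7-(benzyloxy)-4-oxo-4H-chromen-3-yl]-3,3-bis[4-(benzyloxy)phenyl]propanoic acid | OC(=O)[C@@H](c1coc2cc(OCc3ccccc3)ccc2c1=O)C(c1ccc(OCc2ccccc2)cc1)c1ccc(OCc2ccccc2)cc1 | intermediate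
23 | S-phenyl (R)-2-[7-(benzyloxy)-4-oxo-4H-chromen-3-yl]-3,3-bis[4-(benzyloxy)phenyl]propanethioate | O=C(Sc1ccccc1)[C@@H](c1coc2cc(OCc3ccccc3)ccc2c1=O)C(c1ccc(OCc2ccccc2)cc1)c1ccc(OCc2ccccc2)cc1 | intermediate
24 | 2-bromo-5-methoxyphenol | COc1ccc(Br)c(O)c1 | starting material
25 | 2-(benzyloxy)-1-bromo-4-methoxybenzene | COc1ccc(Br)c(OCc2ccccc2)c1 | intermediate
26 | [2-(benzyloxy)-4-methoxyphenyl]lithium (not isolated) | COc1ccc([Li])c(OCc2ccccc2)c1 | intermediate
27 | [2-(benzyloxy)-4-methoxyphenyl]boronic acid | COc1ccc(B(O)O)c(OCc2ccccc2)c1 | intermediate
28 | (R)-7-(benzyloxy)-3-{1-[2-(benzyloxy)-4-methoxyphenyl]-3,3-bis[4-(benzyloxy)phenyl]-1-oxopropan-2-yl}-4H-chromen-4-one | COc1ccc(C(=O)[C@@H](c2coc3cc(OCc4ccccc4)ccc3c2=O)C(c2ccc(OCc3ccccc3)cc2)c2ccc(OCc3ccccc3)cc2)c(OCc2ccccc2)c1 | intermediate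
29 | (R)-7-hydroxy-3-[1-(2-hydroxy-4-methoxyphenyl)-3,3-bis(4-hydroxyphenyl)-1-oxopropan-2-yl]-4H-chromen-4-one | COc1ccc(C(=O)[C@@H](c2coc3cc(O)ccc3c2=O)C(c2ccc(O)cc2)c2ccc(O)cc2)c(O)c1 | target

## Step count and least certain steps

Total: 18 steps. Longest linear sequence: 14 steps (steps 1–7, 10–14, 17 and 18).

**Step 4 (key step).** The most likely failure is slow acetylation or poor discrimination between the two arms, because the diarylmethyl group is far bulkier than the 2-substituents on which this lipase is known to perform and the enzyme is less predictable for β-branched primary alcohols than for secondary ones. Acetylation of the opposite arm is also possible. Fallback: non-enzymatic desymmetrization of 6 with vinyl benzoate under the dinuclear zinc catalyst formed from Et2Zn and the ProPhenol ligand, whose two antipodes allow either sense. This should give (S)-3-hydroxy-2-{bis[4-(benzyloxy)phenyl]methyl}propyl benzoate F1. Silylation (TBSCl, imidazole) gives (R)-3-[(tert-butyldimethylsilyl)oxy]-2-{bis[4-(benzyloxy)phenyl]methyl}propyl benzoate F2, and methanolysis (K2CO3, MeOH) returns to the route at 10.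

**Step 17.** The thioester is α-branched with two large groups, so oxidative addition and transmetalation may be slow. The acyl palladium species may then lose CO and eliminate, and the ortho-alkoxy boronic acid may protodeboronate. Prolonged warming also invites epimerization at C2. Fallback: start from 20, oxidize with Dess–Martin periodinane and isolate aldehyde 21 crude. Quench aryllithium 26 with iodine to obtain 2-(benzyloxy)-1-iodo-4-methoxybenzene F3. Join the two by Nozaki–Hiyama–Kishi coupling (CrCl2, NiCl2 cat., DMF), which is selective for aldehydes over the chromone, to give 7-(benzyloxy)-3-{(2R)-1-[2-(benzyloxy)-4-methoxyphenyl]-3,3-bis[4-(benzyloxy)phenyl]-1-hydroxypropan-2-yl}-4H-chromen-4-one F4 as a mixture of carbinol epimers. A second Dess–Martin oxidation rejoins the route at 28.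

**Step 12.** Condensation of the formamide acetal at a methylene flanked by a tertiary carbon may be sluggish, and at the temperature needed O-methylation of the phenol can compete. Fallback: Claisen formylation of 17 with ethyl formate and NaH in THF, which should give 7-(benzyloxy)-3-{(R)-1,1-bis[4-(benzyloxy)phenyl]-3-[(tert-butyldimethylsilyl)oxy]propan-2-yl}-2-hydroxychroman-4-one F5. The same aqueous HCl in THF then dehydrates it and removes the silyl group, returning to the route at 20.

**Step 10.** Zinc insertion into the β-branched iodide may be incomplete, and the organozinc may be lost by protonation or homocoupling before acyl transfer. Fallback: couple 11 and 14 directly by nickel-catalysed reductive cross-electrophile coupling (NiCl2(dme), 4,4'-di-tert-butyl-2,2'-bipyridine, Zn powder, DMA, rt). The alkyl radical from 11 is captured at an acyl nickel species without a preformed organometallic, and the product is 16.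

**Step 18.** Over-reduction of the C2'=C3' bond or the C1 ketone may accompany removal of the last benzyl groups, and traces of sulfur from step 17 may slow the catalyst and tempt longer reaction times. Fallback: cleave the benzyl ethers of 28 with BCl3 and pentamethylbenzene as cation scavenger in CH2Cl2 at −78 °C, a non-reductive dealkylation that should leave the methyl ether at that temperature and gives 29 directly.

## Further compounds

F1 | step 4 | (S)-3-hydroxy-2-{bis[4-(benzyloxy)phenyl]methyl}propyl benzoate | OC[C@@H](COC(=O)c1ccccc1)C(c1ccc(OCc2ccccc2)cc1)c1ccc(OCc2ccccc2)cc1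
F2 | step 4 | (R)-3-[(tert-butyldimethylsilyl)oxy]-2-{bis[4-(benzyloxy)phenyl]methyl}propyl benzoate | CC(C)(C)[Si](C)(C)OC[C@@H](COC(=O)c1ccccc1)C(c1ccc(OCc2ccccc2)cc1)c1ccc(OCc2ccccc2)cc1
F3 | step 17 | 2-(benzyloxy)-1-iodo-4-methoxybenzene | COc1ccc(I)c(OCc2ccccc2)c1
F4 | step 17 | 7-(benzyloxy)-3-{(2R)-1-[2-(benzyloxy)-4-methoxyphenyl]-3,3-bis[4-(benzyloxy)phenyl]-1-hydroxypropan-2-yl}-4H-chromen-4-one (carbinol epimers) | COc1ccc(C(O)[C@@H](c2coc3cc(OCc4ccccc4)ccc3c2=O)C(c2ccc(OCc3ccccc3)cc2)c2ccc(OCc3ccccc3)cc2)c(OCc2ccccc2)c1
F5 | step 12 | 7-(benzyloxy)-3-{(R)-1,1-bis[4-(benzyloxy)phenyl]-3-[(tert-butyldimethylsilyl)oxy]propan-2-yl}-2-hydroxychroman-4-one (ring centers not assigned) | CC(C)(C)[Si](C)(C)OC[C@@H](C1C(O)Oc2cc(OCc3ccccc3)ccc2C1=O)C(c1ccc(OCc2ccccc2)cc1)c1ccc(OCc2ccccc2)cc1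
F0 | step 10 | none | none
F0 | step 18 | none | none
A1 | alternative 1 | (R)-2-[7-(benzyloxy)-4-oxo-4H-chromen-3-yl]-N-(quinolin-8-yl)propanamide | O=C(Nc1cccc2cccnc12)[C@@H](c1coc2cc(OCc3ccccc3)ccc2c1=O)C
A2 | alternative 1 | 1-(benzyloxy)-4-iodobenzene | Ic1ccc(OCc2ccccc2)cc1
A3 | alternative 1 | (R)-2-[7-(benzyloxy)-4-oxo-4H-chromen-3-yl]-3,3-bis[4-(benzyloxy)phenyl]-N-(quinolin-8-yl)propanamide | O=C(Nc1cccc2cccnc12)[C@@H](c1coc2cc(OCc3ccccc3)ccc2c1=O)C(c1ccc(OCc2ccccc2)cc1)c1ccc(OCc2ccccc2)cc1
A4 | alternative 2 | 4-(benzyloxy)-2-({4-[2-(benzyloxy)-4-methoxyphenyl]-3-{bis[4-(benzyloxy)phenyl]methyl}-4-oxobut-2-en-1-yl}oxy)benzaldehyde (alkene geometry open) | COc1ccc(C(=O)C(=CCOc2cc(OCc3ccccc3)ccc2C=O)C(c2ccc(OCc3ccccc3)cc2)c2ccc(OCc3ccccc3)cc2)c(OCc2ccccc2)c1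
A5 | alternative 2 | (S)-7-(benzyloxy)-3-{(R)-1-[2-(benzyloxy)-4-methoxyphenyl]-3,3-bis[4-(benzyloxy)phenyl]-1-oxopropan-2-yl}chroman-4-one | COc1ccc(C(=O)[C@@H]([C@H]2COc3cc(OCc4ccccc4)ccc3C2=O)C(c2ccc(OCc3ccccc3)cc2)c2ccc(OCc3ccccc3)cc2)c(OCc2ccccc2)c1
A6 | alternative 3 | 7-hydroxy-7'-methoxy-4H,4'H-[3,3'-bichromene]-4,4'-dione | COc1ccc2c(c1)occ(-c1coc3cc(O)ccc3c1=O)c2=O
A7 | alternative 3 | [4-(benzyloxy)phenyl]boronic acid | OB(O)c1ccc(OCc2ccccc2)cc1
A8 | alternative 3 | (2R,3S)-2-[4-(benzyloxy)phenyl]-3-(7-hydroxy-4-oxo-4H-chromen-3-yl)-7-methoxychroman-4-one | COc1ccc2C(=O)[C@@H](c3coc4cc(O)ccc4c3=O)[C@H](c3ccc(OCc4ccccc4)cc3)Oc2c1
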